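Assumption: C15-acetogenin numbering is used (C1 = alkyne CH, C15 = ethyl CH3), so the target is (3E,6R,7R,9S,10S,12S,13R)-9,12-dibromo-6,10:7,13-diepoxypentadec-3-en-1-yne.

**Retrosynthetic overview**
- Target ⇒ deacetyllaurencin: the oxane (last ring) comes from a transannular bromoetherification that forms C10–O and C9–Br together.
- Deacetyllaurencin ⇒ bromo-oxocene carrying a terminal epoxide + (E)-silyl-enynyllithium (C4–C5 bond; the epoxide is the latent C6–OH, so no protecting groups are needed).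
- Oxocene (first ring) ⇒ ring-closing metathesis at C9=C10 of an open-chain ether; C12–Br from C12–OH with inversion.
- Ether ⇒ C13–O bond by a catalyst-controlled copper-carbene O–H insertion (new) of an epoxy alcohol with ethyl 2-diazobutanoate; C12 carbinol by ester reduction and allylboration.
- Epoxy alcohol ⇒ (S)-glycidol by oxidation and allylboration.

**Route**

Step 1
Reactants: 1 (S)-glycidol
Product: 3 (2R,3R)-1,2-epoxyhex-5-en-3-ol, via (R)-oxirane-2-carbaldehyde 2 (not isolated)
Conditions: (COCl)2, DMSO, Et3N, CH2Cl2, −78 °C; cold solution added to l-Ipc2B(allyl) [B-allylbis((1S,2R,3S,5S)-isopinocampheyl)borane, from (−)-α-pinene], Et2O, −78 °C; NaOH, H2O2, 0 °C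
Reagents that add atoms: B-allyldiisopinocampheylborane (l-Ipc2B(allyl)), C=CCB([C@H]1C[C@H]2C[C@@H]([C@@H]1C)C2(C)C)[C@H]1C[C@H]2C[C@@H]([C@@H]1C)C2(C)C
Why: Swern oxidation gives the epoxy aldehyde without touching C6, and Brown asymmetric allylboration (chair transition state, reagent control by the isopinocampheyl groups, which overrides the weak Felkin bias) sets C7 as R, threo to the C6 centre inherited from (S)-glycidol.

Step 2
Reactants: 4 ethyl 2-ethyl-3-oxobutanoate
Product: 5 ethyl 2-diazobutanoate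
Conditions: 4-acetamidobenzenesulfonyl azide, DBU, MeCN, 0 °C to rt
Reagents that add atoms: 4-acetamidobenzenesulfonyl azide, CC(=O)Nc1ccc(cc1)S(=O)(=O)N=[N+]=[N-]
Why: Regitz deacylative diazo transfer: the β-keto ester enolate attacks the sulfonyl azide and the acetyl group leaves as the N-acetylsulfonamide; no stereocentre is involved.

Step 3
Reactants: 3 (2R,3R)-1,2-epoxyhex-5-en-3-ol; 5 ethyl 2-diazobutanoate
Product: 6 ethyl (2R)-2-{[(1R)-1-[(2R)-oxiran-2-yl]but-3-en-1-yl]oxy}butanoate
Conditions: CuCl (5 mol %), NaB[3,5-(CF3)2C6H3]4 (6 mol %), (Sa,S,S)-Ph-SpiroBOX [7,7′-bis((S)-4-phenyl-4,5-dihydrooxazol-2-yl)-1,1′-spirobiindane; antipode if mismatched] (6 mol %), 4 Å molecular sieves, CH2Cl2, 25 °C, 5 (1.5 equiv) added over 4 h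
Reagents that add atoms: none
Why: Proposed new method: catalyst-controlled diastereoselective copper-carbene O–H insertion of an α-alkyl-α-diazo ester into an unprotected, base-sensitive secondary epoxy alcohol. The electrophilic monovalent-copper carbene from 5 is trapped by the hydroxyl of 3 faster than it cyclopropanates the terminal alkene or undergoes β-hydride shift, and the copper-bound oxonium ylide collapses by a ligand-directed 1,2-proton shift that sets C13 as R while forming the C13–O bond under neutral conditions (no alkoxide, hence no Payne migration). The closest known reaction type is the Cu/spiro-bis(oxazoline)-catalysed enantioselective O–H insertion of α-diazopropionates into phenols and of α-aryl diazoacetates into simple alcohols.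

Step 4
Reactants: 6 ethyl (2R)-2-{[(1R)-1-[(2R)-oxiran-2-yl]but-3-en-1-yl]oxy}butanoate
Product: 7 (2R)-2-{[(1R)-1-[(2R)-oxiran-2-yl]but-3-en-1-yl]oxy}butanal
Conditions: i-Bu2AlH (1.1 equiv), CH2Cl2, −78 °C; aq. KNaC4H4O6 work-up; used crude at once
Reagents that add atoms: none
Why: Ester-to-aldehyde reduction with i-Bu2AlH: the chelated aluminium hemiacetal of the α-alkoxy ester is stable at −78 °C, so over-reduction and epoxide opening are avoided and C13 is untouched.

Step 5
Reactants: 7 (2R)-2-{[(1R)-1-[(2R)-oxiran-2-yl]but-3-en-1-yl]oxy}butanal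
Product: 8 (3R,4R)-3-{[(1R)-1-[(2R)-oxiran-2-yl]but-3-en-1-yl]oxy}hept-6-en-4-ol
Conditions: l-Ipc2B(allyl), Et2O, −78 °C; NaOH, H2O2, 0 °C
Reagents that add atoms: B-allyldiisopinocampheylborane (l-Ipc2B(allyl)), C=CCB([C@H]1C[C@H]2C[C@@H]([C@@H]1C)C2(C)C)[C@H]1C[C@H]2C[C@@H]([C@@H]1C)C2(C)C
Why: Brown asymmetric allylboration: the same reagent gives the 12R alcohol (threo to C13) under reagent control and without a Lewis acid, so the epoxide survives.

Step 6
Reactants: 8 (3R,4R)-3-{[(1R)-1-[(2R)-oxiran-2-yl]but-3-en-1-yl]oxy}hept-6-en-4-ol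
Product: 9 (2R,3R,5Z,8R)-2-ethyl-8-[(2R)-oxiran-2-yl]-3,4,7,8-tetrahydro-2H-oxocin-3-ol
Conditions: second-generation Grubbs catalyst (5 mol %), CH2Cl2 (2 mM), 40 °C
Reagents that add atoms: none
Why: Ring-closing olefin metathesis forms C9=C10 and the oxocene (first ring); the gauche vicinal oxygens on both sides of the ether pre-organise the diene, the eight-membered ring enforces the Z olefin, and epoxide and hydroxyl are inert to the Ru carbene.

Step 7
Reactants: 9 (2R,3R,5Z,8R)-2-ethyl-8-[(2R)-oxiran-2-yl]-3,4,7,8-tetrahydro-2H-oxocin-3-ol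
Product: 10 (2R,3S,5Z,8R)-3-bromo-2-ethyl-8-[(2R)-oxiran-2-yl]-3,4,7,8-tetrahydro-2H-oxocine
Conditions: CBr4, (n-C8H17)3P, 1-methylcyclohexene, toluene, 70 °C
Reagents that add atoms: carbon tetrabromide, BrC(Br)(Br)Br
Why: Appel-type bromination: bromide displaces the alkoxyphosphonium ion in an SN2 step with inversion, turning 12R-OH into 12S-Br, while the alkene additive scavenges HBr to spare the epoxide.

Step 8
Reactants: 11 3-(trimethylsilyl)prop-2-ynal
Product: 12 (E)-(4-iodobut-3-en-1-yn-1-yl)trimethylsilane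
Conditions: CHI3, CrCl2, THF, 0 °C
Reagents that add atoms: iodoform, IC(I)I
Why: Takai iodo-olefination: the geminal dichromium species from CHI3 and divalent chromium adds to the aldehyde and eliminates to the E vinyl iodide.

Step 9
Reactants: 12 (E)-(4-iodobut-3-en-1-yn-1-yl)trimethylsilane; 10 (2R,3S,5Z,8R)-3-bromo-2-ethyl-8-[(2R)-oxiran-2-yl]-3,4,7,8-tetrahydro-2H-oxocine
Product: 15 deacetyllaurencin (3E,6R,7R,9Z,12S,13R)-12-bromo-7,13-epoxypentadeca-3,9-dien-1-yn-6-ol, via (E)-4-(trimethylsilyl)but-1-en-3-ynyllithium 13 (not isolated), via 1-trimethylsilyl-deacetyllaurencin 14 (not isolated)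
Conditions: 12 (2.5 equiv), t-BuLi (5 equiv), Et2O, −78 °C; then 10, BF3·OEt2, −78 °C; then MeOH, K2CO3, rt
Reagents that add atoms: none
Why: Iodine–lithium exchange retains the E geometry, the alkenyllithium opens the BF3-activated terminal epoxide at its CH2 end in an SN2 step (C4–C5 bond, C6 configuration retained, C6–OH unmasked), and K2CO3 methanolysis removes the alkynyl silyl group.

Step 10
Reactants: 15 deacetyllaurencin
Product: 16 (3E,6R,7R,9S,10S,12S,13R)-9,12-dibromo-6,10:7,13-diepoxypentadec-3-en-1-yne (target)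
Conditions: TBCO (2,4,4,6-tetrabromocyclohexa-2,5-dienone, 1.1 equiv), CH2Cl2, 0 °C to rt, dark
Reagents that add atoms: 2,4,4,6-tetrabromocyclohexa-2,5-dienone, O=C1C(Br)=CC(Br)(Br)C=C1Br
Why: Biomimetic transannular bromoetherification (key C–O bond): Br+ adds to the peripheral face of the ring Z olefin and the C6 hydroxyl opens the bromonium ion at C10 in the 6-endo mode with anti addition, closing the oxane (second ring) and setting 9S and 10S, the only geometry the tether allows.

**Compound list**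
1 | (S)-glycidol [(S)-oxiran-2-ylmethanol] | OC[C@H]1CO1 | starting material
2 | (R)-oxirane-2-carbaldehyde | O=C[C@H]1CO1 | intermediate
3 | (2R,3R)-1,2-epoxyhex-5-en-3-ol [(1R)-1-[(2R)-oxiran-2-yl]but-3-en-1-ol] | C=CC[C@@H](O)[C@H]1CO1 | intermediate
4 | ethyl 2-ethyl-3-oxobutanoate | CCOC(=O)C(CC)C(C)=O | starting material
5 | ethyl 2-diazobutanoate | CCOC(=O)C(CC)=[N+]=[N-] | intermediate
6 | ethyl (2R)-2-{[(1R)-1-[(2R)-oxiran-2-yl]but-3-en-1-yl]oxy}butanoate | CCOC(=O)[C@@H](CC)O[C@H](CC=C)[C@H]1CO1 | intermediate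
7 | (2R)-2-{[(1R)-1-[(2R)-oxiran-2-yl]but-3-en-1-yl]oxy}butanal | O=C[C@@H](CC)O[C@H](CC=C)[C@H]1CO1 | intermediate
8 | (3R,4R)-3-{[(1R)-1-[(2R)-oxiran-2-yl]but-3-en-1-yl]oxy}hept-6-en-4-ol | C=CC[C@@H](O)[C@@H](CC)O[C@H](CC=C)[C@H]1CO1 | intermediate
9 | (2R,3R,5Z,8R)-2-ethyl-8-[(2R)-oxiran-2-yl]-3,4,7,8-tetrahydro-2H-oxocin-3-ol | O[C@@H]1C/C=C\C[C@H]([C@H]2CO2)O[C@@H]1CC | intermediate
10 | (2R,3S,5Z,8R)-3-bromo-2-ethyl-8-[(2R)-oxiran-2-yl]-3,4,7,8-tetrahydro-2H-oxocine | Br[C@H]1C/C=C\C[C@H]([C@H]2CO2)O[C@@H]1CC | intermediate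
11 | 3-(trimethylsilyl)prop-2-ynal | C[Si](C)(C)C#CC=O | starting material
12 | (E)-(4-iodobut-3-en-1-yn-1-yl)trimethylsilane | C[Si](C)(C)C#C/C=C/I | intermediate
13 | (E)-[4-(trimethylsilyl)but-1-en-3-yn-1-yl]lithium | [Li]/C=C/C#C[Si](C)(C)C | intermediate
14 | 1-trimethylsilyl-deacetyllaurencin [(3E,6R,7R,9Z,12S,13R)-12-bromo-7,13-epoxy-1-(trimethylsilyl)pentadeca-3,9-dien-1-yn-6-ol] | C[Si](C)(C)C#C/C=C/C[C@@H](O)[C@H]1C/C=C\C[C@H](Br)[C@@H](CC)O1 | intermediate
15 | deacetyllaurencin [(3E,6R,7R,9Z,12S,13R)-12-bromo-7,13-epoxypentadeca-3,9-dien-1-yn-6-ol] | C#C/C=C/C[C@@H](O)[C@H]1C/C=C\C[C@H](Br)[C@@H](CC)O1 | intermediate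
16 | (3E,6R,7R,9S,10S,12S,13R)-9,12-dibromo-6,10:7,13-diepoxypentadec-3-en-1-yne | C#C/C=C/C[C@H]1O[C@H]2C[C@H](Br)[C@@H](CC)O[C@@H]1C[C@@H]2Br | target

**Step count and risks**

Total step count: 10. Longest linear sequence: 8 (steps 1, 3, 4, 5, 6, 7, 9, 10).

The three steps most likely to fail:

- **Step 3 (the proposed new O–H insertion).** The risks are β-hydride shift of the carbene to ethyl crotonate and insufficient catalyst control at C13 next to the chiral alcohol. The fallback uses known chemistry and sets out from 3. Commercial ethyl (S)-2-hydroxybutanoate is converted with Tf2O and 2,6-lutidine (CH2Cl2, −78 °C) into ethyl (2S)-2-{[(trifluoromethyl)sulfonyl]oxy}butanoate F1. The sodium alkoxide of 3 (NaH, THF, −40 °C, generated in the presence of F1 to outrun Payne migration) displaces the triflate in an SN2 step with inversion. This gives 6, where the route is rejoined.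

- **Step 7 (bromination of the ring alcohol next to a terminal epoxide at 70 °C).** The risks are epoxide opening by the bromophosphonium reagent and elimination. The fallback sets out from 8 and changes the order of events. The open-chain alcohol 8 is brominated under milder Appel conditions (CBr4, PPh3, 2,6-lutidine, CH2Cl2, 0 °C to rt, inversion) to (2R)-2-[(1R)-1-{[(3R,4S)-4-bromohept-6-en-3-yl]oxy}but-3-en-1-yl]oxirane F2. Ring-closing metathesis of F2 with second-generation Grubbs catalyst then gives 10, where the route is rejoined.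

- **Step 10 (regiochemistry of the transannular bromoetherification).** The risk is 5-exo attack at C9 in place of 6-endo attack at C10. The fallback sets out from 15. If TBCO gives mainly the 5-exo bromo ether (3E,6R,7R,9R,10R,12S,13R)-10,12-dibromo-6,9:7,13-diepoxypentadec-3-en-1-yne F3, this isomer is isolated and ring-expanded by reversible bromide ionisation (ZnBr2, MeNO2, 40 °C). The bridging oxygen displaces bromide at C10 to give the oxiranium ion and bromide returns at C9. This is the oxolane-to-oxane rearrangement of 2-(1-haloalkyl)tetrahydrofurans; both carbons are inverted once, so it delivers the same 9S,10S product 16, where the route ends.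

**Further compounds**
F1 | step 3 | ethyl (2S)-2-{[(trifluoromethyl)sulfonyl]oxy}butanoate | CCOC(=O)[C@H](CC)OS(=O)(=O)C(F)(F)F
F2 | step 7 | (2R)-2-[(1R)-1-{[(3R,4S)-4-bromohept-6-en-3-yl]oxy}but-3-en-1-yl]oxirane | C=CC[C@H](Br)[C@@H](CC)O[C@H](CC=C)[C@H]1CO1
F3 | step 10 | (3E,6R,7R,9R,10R,12S,13R)-10,12-dibromo-6,9:7,13-diepoxypentadec-3-en-1-yne | C#C/C=C/C[C@H]1O[C@@H]2C[C@H]1O[C@H](CC)[C@@H](Br)C[C@H]2Br
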